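The earlier runs and the new flask are simulated on assumed constants; noise was put on by code.

Follow one molecule.

in all of them: starting material 1.9 M

|  | reagent | remark | time |
|---|---|---|---|
| beta | 0.85 M | run made earlier |  |
| gamma | 1.3 M | run made earlier |  |
| flask | 1.71 M |  | 50 min |

| run | time / min | starting material / % | first product / % |
|---|---|---|---|
| beta | 3.00 | 94 | 3 |
| beta | 5.00 | 91 | 3 |
| beta | 8.00 | 88 | 4 |
| beta | 15.0 | 80 | 8 |
| beta | 25.0 | 72 | 13 |
| beta | 40.0 | 66 | 13 |
| gamma | 3.00 | 94 | 2 |
| gamma | 5.00 | 91 | 3 |
| gamma | 8.00 | 82 | 6 |
| gamma | 15.0 | 72 | 10 |
| gamma | 25.0 | 65 | 13 |
| gamma | 40.0 | 53 | 19 |

(standard deviation of a reading: 2 percentage points)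

- percent here means starting material units held: one idle adduct counts as two
- what is said of first product includes idle adduct
- candidate steps: starting material + first product <-> idle adduct; reagent + other mono adduct -> bis adduct; starting material + reagent -> first product; 2 reagent -> homo dimer; reagent + first product -> bis adduct; starting material + reagent -> other mono adduct
- in an amount of first product, one idle adduct counts as one first product

* the starting material standing at 50 min, as a percentage of the starting material charged
* the first product standing at 50 min, as a percentage of the starting material charged
* the other mono adduct standing at 50 min, as a percentage of the starting material charged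
* the bis adduct standing at 50 min, as a percentage of the starting material charged

What can the readings give you? They give f, the first product gained per starting material lost. Pooled over the beta and gamma runs at 40.0 min, f reads 0.395.

Is f the chance of taking the first-product fork? Not if the idle adduct forms. The first product reading counts an idle adduct as one, yet that adduct holds a second starting material unit, lost from the starting material column. Suppose each first product holds such a partner. A departing molecule then becomes first product with chance f, becomes a partner with chance f, and otherwise strays.

What is the stray share? The stray share h is the part of the starting material lost that ends as other mono adduct plus bis adduct, so h = 1 − 2f, which is 0.210. The odds at the fork, a selectivity factor read from these runs, are f/h, or 1.88.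

Where is the weak spot? No column shows the idle adduct, so the partner is my assumption, taken from the candidate step and the counting convention. I commit to it anyway.

The forecast for this flask gives 39% starting material, 22% first product, 31% other mono adduct and 8% bis adduct, and says the unmeasured remainder “must be other mono adduct plus bis adduct”. My h on the forecast's own loss gives those two together 12.8%, less than the forecast's 39.0%.

The flask gives 44.1%, 22.9%, 8.14% and 3.42%.

    starting material + first product ⇌ idle adduct, settled at all times (K = 18.0 M⁻¹)
    reagent + other mono adduct → bis adduct (k = 3.20 × 10⁻⁴ M⁻¹ s⁻¹)
    starting material + reagent → first product (k = 1.70 × 10⁻⁴ M⁻¹ s⁻¹)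
    2 reagent → homo dimer (k = 2.10 × 10⁻⁴ M⁻¹ s⁻¹)
    reagent + first product → bis adduct (k = 6.20 × 10⁻⁵ M⁻¹ s⁻¹)
    starting material + reagent → other mono adduct (k = 8.50 × 10⁻⁵ M⁻¹ s⁻¹)

In this flask, reagent stood at 31.5% of its charge after 25.0 min, when the making of first product had 79% of its turnover behind it and the homo dimer step 87%. The tying up as idle adduct ran alongside, reaching a net turnover of 21.5% by 50.0 min. Here h on the loss gives 11.7% for other mono adduct plus bis adduct, and the flask holds 11.6%. In a neighbouring flask charged with 0.43 M of reagent, h on the loss gives 4.81%, and that neighbouring flask holds 4.66%.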